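**Retrosynthetic overview**
1. The pyranone C-ring is formed last: O1–C2 bond and C2=C3 unsaturation come from oxidative cyclisation of a 2'-hydroxychalcone.
2. The chalcone Cα=Cβ bond is disconnected by Claisen–Schmidt condensation into an A-ring acetophenone and a B-ring aldehyde, used with its phenol unprotected.
3. The aryl–acyl bond of the acetophenone is disconnected by Friedel–Crafts C-acetylation of 3,4,5-trimethoxyphenol.
4. Both benzene rings are bought; only the heterocycle is built.

Assumption: the target (3'-hydroxy-5,6,7,4',5'-pentamethoxyflavone) has no stereocentre, so "single enantiomer" needs no stereocontrol. The route is a proposal from known reaction types and has not been run.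

**Route**

Step 1
Reactants: 1 3,4,5-trimethoxyphenol
Product: 3 1-(6-hydroxy-2,3,4-trimethoxyphenyl)ethanone, via difluoroboron chelate 2 (not isolated)
Conditions: AcOH, BF3·OEt2 (3 equiv), 85 °C, 3 h; then H2O/EtOH, 70 °C
Reagents that add atoms: acetic acid, CC(=O)O
Why: Friedel–Crafts (Nencki-type) C-acetylation occurs at the only free ring positions (C2/C6, equivalent, ortho to OH), and BF3 traps the ketone as the BF2 chelate, which stops over-acylation and is hydrolysed on work-up; no stereocentre forms.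

Step 2
Reactants: 3 1-(6-hydroxy-2,3,4-trimethoxyphenyl)ethanone; 4 3-hydroxy-4,5-dimethoxybenzaldehyde
Product: 6 (E)-3-(3-hydroxy-4,5-dimethoxyphenyl)-1-(6-hydroxy-2,3,4-trimethoxyphenyl)prop-2-en-1-one, via aldol adduct 5 (not isolated)
Conditions: KOH (50% aq., 10 equiv), EtOH, 0 °C to rt, 48 h; then 2 M HCl to pH 3
Reagents that add atoms: none
Why: Claisen–Schmidt (crossed aldol) condensation works because the methyl-ketone enolate adds to a non-enolisable aldehyde whose meta-phenoxide is not conjugated to the formyl group, and E1cB dehydration gives the (E)-enone under thermodynamic control.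

Step 3
Reactants: 6 (E)-3-(3-hydroxy-4,5-dimethoxyphenyl)-1-(6-hydroxy-2,3,4-trimethoxyphenyl)prop-2-en-1-one
Product: 9 3'-hydroxy-5,6,7,4',5'-pentamethoxyflavone, via flavanone 7 (not isolated), via 3-iodoflavanone 8 (not isolated)
Conditions: I2 (10 mol%), DMSO, 130 °C, 2 h; aq. Na2S2O3 work-up
Reagents that add atoms: none
Why: Iodine-catalysed oxidative cyclisation in DMSO proceeds by oxa-Michael closure to the flavanone, α-iodination and loss of HI (DMSO re-oxidises HI to I2), which destroys the transient C2/C3 stereocentres and gives the achiral flavone.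

**Compound list**
1 | 3,4,5-trimethoxyphenol | COc1cc(O)cc(OC)c1OC | starting material
2 | difluoroboron (BF2) O,O-chelate of ketone 3, boron bridging the phenol oxygen and the carbonyl oxygen (not isolated) | CC1=[O+][B-](F)(F)Oc2cc(OC)c(OC)c(OC)c12 | intermediate
3 | 1-(6-hydroxy-2,3,4-trimethoxyphenyl)ethanone (2'-hydroxy-4',5',6'-trimethoxyacetophenone) | CC(=O)c1c(O)cc(OC)c(OC)c1OC | intermediate
4 | 3-hydroxy-4,5-dimethoxybenzaldehyde | COc1cc(C=O)cc(O)c1OC | starting material
5 | aldol adduct, 3-hydroxy-3-(3-hydroxy-4,5-dimethoxyphenyl)-1-(6-hydroxy-2,3,4-trimethoxyphenyl)propan-1-one, racemic (not isolated) | COc1cc(C(O)CC(=O)c2c(O)cc(OC)c(OC)c2OC)cc(O)c1OC | intermediate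
6 | (E)-3-(3-hydroxy-4,5-dimethoxyphenyl)-1-(6-hydroxy-2,3,4-trimethoxyphenyl)prop-2-en-1-one (2'-hydroxychalcone) | COc1cc(/C=C/C(=O)c2c(O)cc(OC)c(OC)c2OC)cc(O)c1OC | intermediate
7 | 2-(3-hydroxy-4,5-dimethoxyphenyl)-5,6,7-trimethoxychroman-4-one (flavanone), racemic (not isolated) | COc1cc(C2CC(=O)c3c(OC)c(OC)c(OC)cc3O2)cc(O)c1OC | intermediate
8 | 2-(3-hydroxy-4,5-dimethoxyphenyl)-3-iodo-5,6,7-trimethoxychroman-4-one (3-iodoflavanone), racemic, C2/C3 configuration not controlled (not isolated) | COc1cc(C2Oc3cc(OC)c(OC)c(OC)c3C(=O)C2I)cc(O)c1OC | intermediate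
9 | 3'-hydroxy-5,6,7,4',5'-pentamethoxyflavone, i.e. 2-(3-hydroxy-4,5-dimethoxyphenyl)-5,6,7-trimethoxy-4H-chromen-4-one, achiral | COc1cc(-c2cc(=O)c3c(OC)c(OC)c(OC)cc3o2)cc(O)c1OC | target

**Totals**
Total step count: 3. Longest linear sequence: 3 steps (1 → 3 → 6 → 9).

**Steps most likely to fail, with fallbacks**

Step 2 (highest risk). The condensation runs on poly-anionic partners with an unprotected phenolic aldehyde, so it may stall, give low conversion or Cannizzaro by-products. Any flavanone 7 formed alongside 6 is harmless, since step 3 passes through it. The fallback sets out from 4 and masks the phenol. Benzylation (BnBr, K2CO3, DMF, 60 °C) gives 3-(benzyloxy)-4,5-dimethoxybenzaldehyde F1. Claisen–Schmidt condensation of this with 3 (KOH, EtOH, rt) gives (E)-3-[3-(benzyloxy)-4,5-dimethoxyphenyl]-1-(6-hydroxy-2,3,4-trimethoxyphenyl)prop-2-en-1-one F2. I2 (cat.)/DMSO at 130 °C then gives 3'-benzyloxy-5,6,7,4',5'-pentamethoxyflavone F3. Hydrogenolysis (H2 1 atm, Pd/C, EtOAc/MeOH, rt, stopped at full debenzylation so the C2=C3 bond is kept) comes back to the route at 9.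

Step 3. The electron-rich phenolic B-ring could be iodinated, HI could cleave the 5-OMe peri to the carbonyl, or the reaction could stop at the flavanone. The fallback sets out from 6 and replaces the one-pot iodine chemistry by a stepwise, iodine-free sequence. Isomerisation with NaOAc in refluxing EtOH gives flavanone 7, now isolated. Acetylation (Ac2O, pyridine, rt) gives 2,3-dimethoxy-5-(5,6,7-trimethoxy-4-oxochroman-2-yl)phenyl acetate F4. Dehydrogenation with DDQ in refluxing dioxane gives 3'-acetoxy-5,6,7,4',5'-pentamethoxyflavone F5. Methanolysis (K2CO3, MeOH, rt) comes back to the route at 9.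

Step 1. Hot BF3 may demethylate the methoxy group ortho to the new carbonyl, stop at the O-acetate, or leave a chelate that resists hydrolysis. The fallback sets out from 1 and uses a Houben–Hoesch acylation instead. MeCN, ZnCl2 and HCl gas in Et2O at 0 °C give 1-(6-hydroxy-2,3,4-trimethoxyphenyl)ethan-1-iminium chloride F6, which is filtered off. Hydrolysis in refluxing water comes back to the route at 3.

**Further compounds**
F1 | step 2 | 3-(benzyloxy)-4,5-dimethoxybenzaldehyde | COc1cc(C=O)cc(OCc2ccccc2)c1OC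
F2 | step 2 | (E)-3-[3-(benzyloxy)-4,5-dimethoxyphenyl]-1-(6-hydroxy-2,3,4-trimethoxyphenyl)prop-2-en-1-one | COc1cc(/C=C/C(=O)c2c(O)cc(OC)c(OC)c2OC)cc(OCc2ccccc2)c1OC
F3 | step 2 | 3'-benzyloxy-5,6,7,4',5'-pentamethoxyflavone | COc1cc(-c2cc(=O)c3c(OC)c(OC)c(OC)cc3o2)cc(OCc2ccccc2)c1OC
F4 | step 3 | 2,3-dimethoxy-5-(5,6,7-trimethoxy-4-oxochroman-2-yl)phenyl acetate (racemic) | CC(=O)Oc1cc(C2CC(=O)c3c(OC)c(OC)c(OC)cc3O2)cc(OC)c1OC
F5 | step 3 | 3'-acetoxy-5,6,7,4',5'-pentamethoxyflavone | CC(=O)Oc1cc(-c2cc(=O)c3c(OC)c(OC)c(OC)cc3o2)cc(OC)c1OC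
F6 | step 1 | 1-(6-hydroxy-2,3,4-trimethoxyphenyl)ethan-1-iminium chloride | CC(=[NH2+])c1c(O)cc(OC)c(OC)c1OC.[Cl-]
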